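**Retrosynthetic overview**

1. The anisate goes on last, by selective acylation of the secondary C4–OH of the free ketol diol, which is released from its C4 silyl ether.
2. Key disconnection: the cyclopentanone ring (C1, C2, C3, C3a, C8a) is closed last from a trans-fused γ-enol lactone (ring O between C1 and C3, exocyclic C1=CH2) and an isopropyl nucleophile; acyl substitution at C3 releases the C1/C2 enolate, which closes the C2–C3 bond, so the ring oxygen is exchanged for the former exocyclic carbon.
3. Enabling feature: this ring holds a β-ketol, C1(=O)–C2H2–C3(OH)(i-Pr), whose two oxygenated carbons sit on the ring-fusion atoms C8a/C3a and can be tied through one oxygen; C8a is quaternary, so only the exocyclic enol ester and only the C2 enolate can form.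
4. The enol lactone comes from a cycloheptene γ,δ-unsaturated acid (Pd-catalysed oxidative lactonisation); the seven-membered ring is made before it by ring-closing metathesis of a triene acid.
5. The triene acid, with C8a, C3a and C4 set, comes from one dianionic Ireland–Claisen rearrangement of an allyl β-hydroxy ester (chiral-pool chlorohydrin plus an E-dienol). Ring order: cycloheptene, temporary lactone, cyclopentanone.

Key step: step 8

Remark: locants in the text follow the azulenone numbering of the target (C1 ring ketone, C2, C3 isopropyl carbinol, C3a, C4 ester-bearing carbon, C5, C6 methyl-bearing alkene carbon, C7, C8, C8a methyl-bearing quaternary carbon); the face selection of the dianionic Claisen step is assumed to follow that of Fráter–Seebach alkylations.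

**Route**

Step 1
Reactants: 1 pent-1-en-4-yne
Product: 4 (2E)-3-methylhexa-2,5-dien-1-ol, via alkenylalane 2 (not isolated), via lithium alkenylaluminate 3 (not isolated)
Conditions: Me3Al (2 equiv), Cp2ZrCl2 (0.2 equiv), CH2Cl2, 0 → 23 °C; excess Me3Al removed in vacuo; n-BuLi (1 equiv), THF–hexane, −78 → 0 °C; (CH2O)n, 23 °C; aq. HCl
Reagents that add atoms: trimethylaluminium, C[Al](C)C; formaldehyde (as paraformaldehyde), C=O
Why: Zirconium-catalysed syn-methylalumination of the terminal alkyne (Negishi carboalumination) is regio- and stereoselective and leaves the isolated alkene alone, and hydroxymethylation of the derived ate complex retains the alkene geometry, so the E-trisubstituted allylic alcohol should result.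

Step 2
Reactants: 5 ethyl (3R)-4-chloro-3-hydroxybutanoate
Product: 7 ethyl (3S)-3-hydroxy-5-methylhex-5-enoate, via epoxy ester 6 (not isolated)
Conditions: isopropenylMgBr (3 equiv), CuI (10 mol %), THF, −40 → −10 °C; aq. NH4Cl
Reagents that add atoms: isopropenylmagnesium bromide, CC(=C)[Mg]Br
Why: The magnesium alkoxide of the chlorohydrin closes to the terminal epoxide, which a copper-catalysed Grignard addition opens at the unhindered CH2 (SN2), so the carbinol stereocentre is not touched and only its descriptor changes from R to S.

Step 3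
Reactants: 7 ethyl (3S)-3-hydroxy-5-methylhex-5-enoate; 4 (2E)-3-methylhexa-2,5-dien-1-ol
Product: 8 (2E)-3-methylhexa-2,5-dien-1-yl (3S)-3-hydroxy-5-methylhex-5-enoate
Conditions: distannoxane transesterification catalyst [Bu2Sn(NCS)OSn(OH)Bu2]2 (2 mol %), toluene, reflux, EtOH distilled off
Reagents that add atoms: none
Why: Tin-catalysed transesterification under neutral conditions exchanges the ethoxy group for the primary allylic alcohol while ethanol is removed, and it should leave the β-hydroxy group, the skipped diene and the stereocentre unchanged.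

Step 4
Reactants: 8 (2E)-3-methylhexa-2,5-dien-1-yl (3S)-3-hydroxy-5-methylhex-5-enoate
Product: 10 (2S,3S)-3-hydroxy-5-methyl-2-[(3S)-3-methylhexa-1,5-dien-3-yl]hex-5-enoic acid, via chelated dilithium dianion 9 (not isolated)
Conditions: LDA (2.3 equiv), THF, −78 → 23 °C, then 40 °C; aq. HCl to pH 3
Reagents that add atoms: none
Why: In this dianionic (chelate-controlled) Ireland–Claisen rearrangement the lithium chelate between alkoxide and enolate oxygen fixes the enolate geometry, the allyl unit is delivered to the enolate face anti to the carbinol substituent as in a Fráter–Seebach alkylation (2,3-anti, 2S), and the chair transition state with the E-alkene puts the methyl group axial, which sets the quaternary centre as 3′S.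

Step 5
Reactants: 10 (2S,3S)-3-hydroxy-5-methyl-2-[(3S)-3-methylhexa-1,5-dien-3-yl]hex-5-enoic acid
Product: 12 (2S,3S)-3-[(tert-butyldimethylsilyl)oxy]-5-methyl-2-[(3S)-3-methylhexa-1,5-dien-3-yl]hex-5-enoic acid, via bis-silylated acid 11 (not isolated)
Conditions: TBSOTf (2.5 equiv), 2,6-lutidine (4 equiv), CH2Cl2, −78 → 0 °C; then AcOH–THF–H2O, 23 °C
Reagents that add atoms: tert-butyldimethylsilyl trifluoromethanesulfonate, CC(C)(C)[Si](C)(C)OS(=O)(=O)C(F)(F)F
Why: Silylation with the silyl triflate covers the hindered secondary alcohol and, for a time, the acid, and the labile silyl ester is then hydrolysed selectively by aqueous acetic acid, with no stereocentre involved.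

Step 6
Reactants: 12 (2S,3S)-3-[(tert-butyldimethylsilyl)oxy]-5-methyl-2-[(3S)-3-methylhexa-1,5-dien-3-yl]hex-5-enoic acid
Product: 13 (1S,2S,7S)-7-[(tert-butyldimethylsilyl)oxy]-2-ethenyl-2,5-dimethylcyclohept-4-ene-1-carboxylic acid
Conditions: Grubbs II catalyst (5 mol %), CH2Cl2 (5 mM), 40 °C
Reagents that add atoms: none
Why: In this ring-closing metathesis the ruthenium carbene should load on the unhindered allyl terminus and close on the 1,1-disubstituted methallyl alkene to give the trisubstituted cycloheptene, while the vinyl group on the quaternary carbon is too hindered to load and could only form a cyclobutene with the allyl group, so it should survive.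

Step 7
Reactants: 13 (1S,2S,7S)-7-[(tert-butyldimethylsilyl)oxy]-2-ethenyl-2,5-dimethylcyclohept-4-ene-1-carboxylic acid
Product: 14 (3aS,4S,8aR)-4-[(tert-butyldimethylsilyl)oxy]-6,8a-dimethyl-1-methylidene-1,3a,4,5,8,8a-hexahydro-3H-cyclohepta[c]furan-3-one
Conditions: Pd(OAc)2 (10 mol %), NaOAc (2 equiv), O2 (1 atm), DMSO, 40 °C
Reagents that add atoms: none
Why: Palladium(II)-catalysed aerobic oxidative lactonisation of the γ,δ-unsaturated acid (Wacker-type 5-exo oxypalladation, then β-hydride elimination) should engage only the terminal vinyl group, the quaternary neighbour allows only the exocyclic enol double bond, and the trans relation of carboxyl and vinyl groups gives the trans-fused lactone without touching a stereocentre.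

Step 8
Reactants: 14 (3aS,4S,8aR)-4-[(tert-butyldimethylsilyl)oxy]-6,8a-dimethyl-1-methylidene-1,3a,4,5,8,8a-hexahydro-3H-cyclohepta[c]furan-3-one
Product: 16 (3R,3aS,4S,8aR)-4-[(tert-butyldimethylsilyl)oxy]-3-hydroxy-6,8a-dimethyl-3-(propan-2-yl)-3,3a,4,5,8,8a-hexahydroazulen-1(2H)-one, via ring-opened keto cerium enolate 15 (not isolated)
Conditions: i-PrMgCl (1.1 equiv), anhydrous CeCl3 (1.3 equiv), THF, −78 °C, then slowly to 0 °C; pH 7 buffer at 0 °C
Reagents that add atoms: isopropylmagnesium chloride, CC(C)[Mg]Cl
Why: Proposed new method: the isopropylcerium reagent adds to the only carbonyl group of 14, the enol-ester C=O, and the adduct collapses with loss of the enolate oxygen to give the isopropyl ketone together with the regiodefined C2 enolate 15, which then attacks the new ketone, so that the ring oxygen of the lactone is exchanged for the former exocyclic CH2 and the C1 ketone is unveiled. The closest known reaction types are the Fujimoto–Belleau reaction (Grignard addition to an enol lactone, then aldol closure) and the cleavage of enol esters by organometallic reagents to regiodefined enolates; what has not been shown is the direct closure to a five-membered ketol from a 5-methylidene γ-lactone with a secondary alkyl nucleophile. The cyclopentanone ring closes by a 5-(enolendo)-exo-trig aldol addition (C2–C3 bond), a mode that Baldwin's rules rate as disfavoured but by which 1,4-diketones are routinely cyclised; here the two partners are held gauche on the ring-fusion carbons and the quaternary C8a adds a gem-disubstituent effect. The only new stereocentre, C3, is set by the substrate: with the trans fusion at C3a/C8a already fixed, the isopropyl group takes the open face next to H-3a and the metal-bound oxygen the face of the C8a methyl group and the C3a–C4 bond, which gives 3R and should also be the more stable ketol if the aldol is reversible. The step needs addition instead of deprotonation at C3a (the C3a enolate would expel the C4 silyloxy group), no second addition and no dehydration; the weakly basic organocerium reagent, the fact that the C1 carbonyl stays masked as its enolate until ring closure, one equivalent of reagent and a cold neutral quench should secure this.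

Step 9
Reactants: 16 (3R,3aS,4S,8aR)-4-[(tert-butyldimethylsilyl)oxy]-3-hydroxy-6,8a-dimethyl-3-(propan-2-yl)-3,3a,4,5,8,8a-hexahydroazulen-1(2H)-one
Product: 17 (3R,3aS,4S,8aR)-3,4-dihydroxy-6,8a-dimethyl-3-(propan-2-yl)-3,3a,4,5,8,8a-hexahydroazulen-1(2H)-one
Conditions: HF·pyridine, pyridine, THF, 0 → 23 °C
Reagents that add atoms: none
Why: Fluoride-mediated silyl ether cleavage with buffered HF·pyridine avoids the basic conditions that could start retro-aldol cleavage or dehydration of the β-ketol, and no stereocentre is touched.

Step 10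
Reactants: 17 (3R,3aS,4S,8aR)-3,4-dihydroxy-6,8a-dimethyl-3-(propan-2-yl)-3,3a,4,5,8,8a-hexahydroazulen-1(2H)-one
Product: 18 (3R,3aS,4S,8aR)-3-hydroxy-6,8a-dimethyl-1-oxo-3-(propan-2-yl)-1,2,3,3a,4,5,8,8a-octahydroazulen-4-yl 4-methoxybenzoate
Conditions: 4-MeOC6H4COCl (1.5 equiv), Et3N (3 equiv), DMAP (0.5 equiv), CH2Cl2, 0 → 23 °C
Reagents that add atoms: 4-methoxybenzoyl chloride, COc1ccc(cc1)C(Cl)=O
Why: DMAP-catalysed acyl transfer should acylate only the secondary C4 alcohol, because the tertiary C3 carbinol is far too hindered, and it proceeds with retention at C4.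

**Compound list**

1 | pent-1-en-4-yne | C=CCC#C | starting material
2 | dimethyl[(1E)-2-methylpenta-1,4-dien-1-yl]alane | C=CC/C(C)=C/[Al](C)C | intermediate (not isolated)
3 | lithium butyl(dimethyl)[(1E)-2-methylpenta-1,4-dien-1-yl]aluminate | [Li+].CCCC[Al-](C)(C)/C=C(\C)CC=C | intermediate (not isolated)
4 | (2E)-3-methylhexa-2,5-dien-1-ol | C=CC/C(C)=C/CO | intermediate
5 | ethyl (3R)-4-chloro-3-hydroxybutanoate | CCOC(=O)C[C@@H](O)CCl | starting material
6 | ethyl 2-[(2R)-oxiran-2-yl]acetate | CCOC(=O)C[C@@H]1CO1 | intermediate (not isolated)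
7 | ethyl (3S)-3-hydroxy-5-methylhex-5-enoate | CCOC(=O)C[C@@H](O)CC(C)=C | intermediate
8 | (2E)-3-methylhexa-2,5-dien-1-yl (3S)-3-hydroxy-5-methylhex-5-enoate | C=CC/C(C)=C/COC(=O)C[C@@H](O)CC(C)=C | intermediate
9 | chelated dilithium dianion of 8 (lithium alkoxide and lithium ester enolate, O–Li cis to the carbinol-bearing carbon) | [Li]O/C(OC/C=C(\C)CC=C)=C\[C@@H](O[Li])CC(C)=C | intermediate (not isolated)
10 | (2S,3S)-3-hydroxy-5-methyl-2-[(3S)-3-methylhexa-1,5-dien-3-yl]hex-5-enoic acid | C=CC[C@@](C)(C=C)[C@H](C(=O)O)[C@@H](O)CC(C)=C | intermediate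
11 | tert-butyldimethylsilyl (2S,3S)-3-[(tert-butyldimethylsilyl)oxy]-5-methyl-2-[(3S)-3-methylhexa-1,5-dien-3-yl]hex-5-enoate | C=CC[C@@](C)(C=C)[C@H](C(=O)O[Si](C)(C)C(C)(C)C)[C@@H](O[Si](C)(C)C(C)(C)C)CC(C)=C | intermediate (not isolated)
12 | (2S,3S)-3-[(tert-butyldimethylsilyl)oxy]-5-methyl-2-[(3S)-3-methylhexa-1,5-dien-3-yl]hex-5-enoic acid | C=CC[C@@](C)(C=C)[C@H](C(=O)O)[C@@H](O[Si](C)(C)C(C)(C)C)CC(C)=C | intermediate
13 | (1S,2S,7S)-7-[(tert-butyldimethylsilyl)oxy]-2-ethenyl-2,5-dimethylcyclohept-4-ene-1-carboxylic acid | CC(C)(C)[Si](C)(C)O[C@H]1CC(C)=CC[C@@](C)(C=C)[C@@H]1C(=O)O | intermediate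
14 | (3aS,4S,8aR)-4-[(tert-butyldimethylsilyl)oxy]-6,8a-dimethyl-1-methylidene-1,3a,4,5,8,8a-hexahydro-3H-cyclohepta[c]furan-3-one (trans-fused enol lactone) | CC(C)(C)[Si](C)(C)O[C@H]1CC(C)=CC[C@@]2(C)C(=C)OC(=O)[C@H]12 | intermediate
15 | dichlorocerium enolate of the ring-opened 1,4-diketone (cycloheptene with the enolised acetyl group on the quaternary carbon and a 2-methylpropanoyl group on the neighbouring carbon, trans) | CC(C)(C)[Si](C)(C)O[C@H]1CC(C)=CC[C@@](C)(C(=C)O[Ce](Cl)Cl)[C@@H]1C(=O)C(C)C | intermediate (not isolated)
16 | (3R,3aS,4S,8aR)-4-[(tert-butyldimethylsilyl)oxy]-3-hydroxy-6,8a-dimethyl-3-(propan-2-yl)-3,3a,4,5,8,8a-hexahydroazulen-1(2H)-one | CC(C)(C)[Si](C)(C)O[C@H]1CC(C)=CC[C@@]2(C)C(=O)C[C@@](O)(C(C)C)[C@H]12 | intermediate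
17 | (3R,3aS,4S,8aR)-3,4-dihydroxy-6,8a-dimethyl-3-(propan-2-yl)-3,3a,4,5,8,8a-hexahydroazulen-1(2H)-one | O[C@H]1CC(C)=CC[C@@]2(C)C(=O)C[C@@](O)(C(C)C)[C@H]12 | intermediate
18 | (3R,3aS,4S,8aR)-3-hydroxy-6,8a-dimethyl-1-oxo-3-(propan-2-yl)-1,2,3,3a,4,5,8,8a-octahydroazulen-4-yl 4-methoxybenzoate | COc1ccc(C(=O)O[C@H]2CC(C)=CC[C@@]3(C)C(=O)C[C@@](O)(C(C)C)[C@H]23)cc1 | target

**Count and risks**

Total step count: 10. Longest linear sequence: 9 steps (1 → 4 → 8 → 10 → 12 → 13 → 14 → 16 → 17 → 18; the branch from 5 is equally long).

The three steps most likely to fail: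

1. Step 8 (the step with the label). What may go wrong: deprotonation at C3a in place of addition, followed by β-elimination of the silyloxy group; hydride transfer from the isopropyl reagent; proton shuffling in the keto enolate before the slow enolendo closure; loss of water from the ketol. The fallback uses known chemistry only and builds the ring stepwise. It sets out from 13: amide coupling with N,O-dimethylhydroxylamine (EDC, HOBt) should give Weinreb amide F1; isopropyllithium or i-PrMgCl·LiCl should convert it into isopropyl ketone F2; Tsuji–Wacker oxidation of the vinyl group (PdCl2, CuCl, O2, DMF–H2O) should give 1,4-diketone F3; kinetic deprotonation of the methyl ketone (LDA, THF, −78 → 0 °C) or an amine-catalysed aldol addition should then close the ring to 16, where the route is rejoined.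

2. Step 4. What may go wrong: incomplete face selection in the chelated dianion (2,3-syn isomer), slow rearrangement at the fully substituted alkene terminus, base-induced isomerisation of the skipped diene. The fallback replaces chelate control by reagent control. It sets out from 8: silylation (TBSOTf, 2,6-lutidine) should give silyl ether F4; an enantioselective boron-enolate Ireland–Claisen rearrangement with a chiral C2-symmetric bis-sulfonamide bromoborane and a tertiary amine, the controller being chosen to match the existing stereocentre, should give acid 12 directly, where the route is rejoined (step 5 is then not needed).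

3. Step 7. What may go wrong: oxypalladation or Pd–H isomerisation at the ring alkene, or slow closure to the trans-fused lactone. The fallback separates oxidation and ring closure. It sets out from 13: Tsuji–Wacker oxidation (PdCl2, CuCl, O2, DMF–H2O) should give γ-keto acid F5; dehydrative enol lactonisation (Ac2O, NaOAc, 100 °C) should give 14, where the route is rejoined.

**Further compounds**

F1 | step 8 | (1S,2S,7S)-7-[(tert-butyldimethylsilyl)oxy]-2-ethenyl-N-methoxy-N,2,5-trimethylcyclohept-4-ene-1-carboxamide | CC(C)(C)[Si](C)(C)O[C@H]1CC(C)=CC[C@@](C)(C=C)[C@@H]1C(=O)N(C)OC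
F2 | step 8 | 1-[(1S,2S,7S)-7-[(tert-butyldimethylsilyl)oxy]-2-ethenyl-2,5-dimethylcyclohept-4-en-1-yl]-2-methylpropan-1-one | CC(C)(C)[Si](C)(C)O[C@H]1CC(C)=CC[C@@](C)(C=C)[C@@H]1C(=O)C(C)C
F3 | step 8 | 1-[(1S,2R,7S)-2-acetyl-7-[(tert-butyldimethylsilyl)oxy]-2,5-dimethylcyclohept-4-en-1-yl]-2-methylpropan-1-one | CC(C)(C)[Si](C)(C)O[C@H]1CC(C)=CC[C@@](C)(C(C)=O)[C@@H]1C(=O)C(C)C
F4 | step 4 | (2E)-3-methylhexa-2,5-dien-1-yl (3S)-3-[(tert-butyldimethylsilyl)oxy]-5-methylhex-5-enoate | C=CC/C(C)=C/COC(=O)C[C@@H](O[Si](C)(C)C(C)(C)C)CC(C)=C
F5 | step 7 | (1S,2R,7S)-2-acetyl-7-[(tert-butyldimethylsilyl)oxy]-2,5-dimethylcyclohept-4-ene-1-carboxylic acid | CC(C)(C)[Si](C)(C)O[C@H]1CC(C)=CC[C@@](C)(C(C)=O)[C@@H]1C(=O)O
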